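**Retrosynthetic overview**
Rings: A = bromocyclohexane holding the C(OH)CH3 carbon, B = central cyclohexane, C and D = the two five-membered rings of the bicyclo[2.2.1]heptane. Order of formation: C + D + a five-membered forerunner of B in one Diels–Alder step, then B by ring expansion, then A by metathesis.
End game: both tertiary alcohols come from Markovnikov oxymercuration (exo on the norbornene, trans-diaxial on the ring A alkene). The ketone left in ring B is removed through its tosylhydrazone.
Key disconnection: ring B cyclohexanone <= cyclopentanol carrying an (E)-trisubstituted alkenyl group. Br+ triggers a semipinacol 1,2-shift that inserts the methyl-bearing carbon into the ring.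
Enabling feature: in ring B the quaternary C(CH3) is bonded to the CHBr carbon of ring A, to the A/B fusion CH and to an unsubstituted ring B CH2. The array Br–CH–C(quaternary)–CH2 is the retron of a halonium-induced 1,2-alkyl shift whose carbonyl ends on that CH2.
The cyclopentanol comes from an alkenyllithium and a tricyclic ketone. That ketone is made by intramolecular Diels–Alder reaction of a 1,2-disubstituted cyclopentadiene (Stetter reaction, aldol condensation, reduction, dehydration).

Key step: step 16

Remark: the silyloxy/carbinol carbon of 3 to 14 is a temporary stereocentre. It serves only to make the two Diels–Alder faces separable as diastereomers and is erased in step 10.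

**Step 1**
Reactants: 1 methyl 4-oxobutanoate; 2 2-allyl-4,4,5,5-tetramethyl-1,3,2-dioxaborolane
Product: 3 methyl (4R)-4-hydroxyhept-6-enoate
Conditions: (S)-3,3'-bis(2,4,6-triisopropylphenyl)-1,1'-binaphthyl-2,2'-diyl hydrogen phosphate (5 mol %), PhMe, −30 °C; aq NaHCO3
Reagents that add atoms: none
Why: Chiral-phosphoric-acid-catalysed asymmetric allylboration through a closed chair transition state should set the carbinol centre, the catalyst antipode being chosen for the R alcohol, and the crude product is silylated at once to prevent lactonisation.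

**Step 2**
Reactants: 3 methyl (4R)-4-hydroxyhept-6-enoate
Product: 4 methyl (4R)-4-[(tert-butyldimethylsilyl)oxy]hept-6-enoate
Conditions: TBSCl, imidazole, DMF, 23 °C
Reagents that add atoms: tert-butyldimethylsilyl chloride CC(C)(C)[Si](C)(C)Cl
Why: Standard silyl ether formation protects the alcohol against lactol formation and against the basic and reducing steps that follow.

**Step 3**
Reactants: 4 methyl (4R)-4-[(tert-butyldimethylsilyl)oxy]hept-6-enoate
Product: 5 (4R)-4-[(tert-butyldimethylsilyl)oxy]hept-6-enal
Conditions: DIBAL-H (1.05 equiv), CH2Cl2, −78 °C; aq Rochelle salt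
Reagents that add atoms: none
Why: Partial ester reduction should stop at the aluminium hemiacetal at low temperature and release the aldehyde on work-up.

**Step 4**
Reactants: 5 (4R)-4-[(tert-butyldimethylsilyl)oxy]hept-6-enal; 6 4-methylpent-1-en-3-one
Product: 7 (9R)-9-[(tert-butyldimethylsilyl)oxy]-2-methyldodec-11-ene-3,6-dione
Conditions: 3-benzyl-5-(2-hydroxyethyl)-4-methylthiazolium chloride (20 mol %), Et3N, EtOH, 75 °C
Reagents that add atoms: none
Why: In this Stetter reaction the carbene-derived acyl anion equivalent of the aliphatic aldehyde adds 1,4 to the vinyl ketone and gives the 1,4-diketone without touching the isolated alkene.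

**Step 5**
Reactants: 7 (9R)-9-[(tert-butyldimethylsilyl)oxy]-2-methyldodec-11-ene-3,6-dione
Product: 8 2-[2-(tert-butyldimethylsilyloxy)pent-4-enyl]-3-isopropylcyclopent-2-en-1-one (silyloxy centre unchanged)
Conditions: KOH, EtOH/H2O, reflux
Reagents that add atoms: none
Why: In this intramolecular aldol condensation only the aldol from the chain CH2 onto the isopropyl ketone can dehydrate, so the reversible alternatives should drain into the tetrasubstituted enone that puts the tether and the isopropyl group on adjacent ring carbons.

**Step 6**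
Reactants: 8 2-[2-(tert-butyldimethylsilyloxy)pent-4-enyl]-3-isopropylcyclopent-2-en-1-one
Product: 9 2-[2-(tert-butyldimethylsilyloxy)pent-4-enyl]-3-isopropylcyclopent-2-en-1-ol (ring carbinol epimers)
Conditions: DIBAL-H, CH2Cl2, −78 °C; aq Rochelle salt
Reagents that add atoms: none
Why: This is a 1,2-reduction of the enone, and the new carbinol configuration is irrelevant because the centre is lost in the next step.

**Step 7**
Reactants: 9 2-[2-(tert-butyldimethylsilyloxy)pent-4-enyl]-3-isopropylcyclopent-2-en-1-ol
Product: 11 3-(tert-butyldimethylsilyloxy)-9-isopropyltricyclo[5.2.1.0^1,5]dec-8-ene (cyclopentane exo-fused; silyloxy group anti to the methano bridge), via cyclopentadiene 10 (not isolated)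
Conditions: camphorsulfonic acid (5 mol %), 4 Å MS, PhMe, 23 °C; then Et3N (10 mol %), BHT, PhMe (0.01 M), 125 °C; chromatographic removal of the diastereomeric adduct
Reagents that add atoms: none
Why: Acid dehydration gives cyclopentadienes that interconvert by 1,5-H shifts, only the isomer with the tether on a diene terminus can undergo the intramolecular Diels–Alder reaction, the three-atom tether forces the exo-fused five-membered ring and thereby fixes the three new centres relative to each other, and the silyloxy centre makes the two facial adducts diastereomers so that separation secures the absolute configuration.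

**Step 8**
Reactants: 11 3-(tert-butyldimethylsilyloxy)-9-isopropyltricyclo[5.2.1.0^1,5]dec-8-ene
Product: 13 3-(tert-butyldimethylsilyloxy)-9-isopropyltricyclo[5.2.1.0^1,5]decan-9-ol (OH exo; isopropyl endo), via organomercurial 12 (not isolated)
Conditions: Hg(OAc)2, THF/H2O, 23 °C; then NaBH4, aq NaOH, 0 °C
Reagents that add atoms: water O
Why: Oxymercuration–demercuration of a norbornene proceeds by exo attack without skeletal rearrangement and with Markovnikov orientation, so the hydroxyl should arrive exo on the isopropyl-bearing carbon, which also removes the strained alkene before the bromination step.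

**Step 9**
Reactants: 13 3-(tert-butyldimethylsilyloxy)-9-isopropyltricyclo[5.2.1.0^1,5]decan-9-ol
Product: 14 9-isopropyltricyclo[5.2.1.0^1,5]decane-3,9-diol
Conditions: TBAF, THF, 23 °C
Reagents that add atoms: none
Why: Fluoride-induced desilylation frees the secondary alcohol and leaves the hindered tertiary alcohol untouched.

**Step 10**
Reactants: 14 9-isopropyltricyclo[5.2.1.0^1,5]decane-3,9-diol
Product: 15 9-hydroxy-9-isopropyltricyclo[5.2.1.0^1,5]decan-3-one
Conditions: Dess–Martin periodinane, NaHCO3, CH2Cl2, 23 °C
Reagents that add atoms: none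
Why: Dess–Martin oxidation converts only the secondary alcohol, erases the temporary stereocentre and gives the cyclopentanone whose ring is the forerunner of ring B.

**Step 11**
Reactants: 15 9-hydroxy-9-isopropyltricyclo[5.2.1.0^1,5]decan-3-one; 16 2-bromopropene
Product: 17 9-hydroxy-9-isopropyl-4-(prop-1-en-2-yl)tricyclo[5.2.1.0^1,5]decan-3-one (isopropenyl anti to the methano bridge)
Conditions: LiHMDS (2.3 equiv), Pd2(dba)3 (2.5 mol %), 1,2,3,4,5-pentaphenyl-1'-(di-tert-butylphosphino)ferrocene (5 mol %), THF, 23 to 50 °C; AcOH quench at −78 °C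
Reagents that add atoms: none
Why: Palladium-catalysed ketone α-alkenylation should occur at the CH2 next to the ring-fusion CH rather than at the CH2 next to the quaternary bridgehead, and the epimerisable new centre should settle with the isopropenyl group trans to the neighbouring norbornane CH2.

**Step 12**
Reactants: 18 but-2-yn-1-ol
Product: 20 (E)-3-iodobut-2-en-1-ol, via alkenylzirconocene 19 (not isolated)
Conditions: Cp2Zr(H)Cl (2.2 equiv), THF, 0 to 23 °C; I2, −78 °C
Reagents that add atoms: iodine II
Why: Hydrozirconation adds H and Zr syn with zirconium on the carbon remote from the zirconium alkoxide, and iodinolysis with retention should give the E iodide.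

**Step 13**
Reactants: 20 (E)-3-iodobut-2-en-1-ol
Product: 21 (E)-1-bromo-3-iodobut-2-ene
Conditions: CBr4, PPh3, CH2Cl2, 0 °C
Reagents that add atoms: carbon tetrabromide BrC(Br)(Br)Br
Why: The Appel reaction converts the primary allylic alcohol to the bromide under neutral conditions without changing the alkene geometry.

**Step 14**
Reactants: 21 (E)-1-bromo-3-iodobut-2-ene; 22 vinylmagnesium bromide
Product: 23 (E)-2-iodohexa-2,5-diene
Conditions: CuI (10 mol %), THF, −40 °C
Reagents that add atoms: none
Why: In this copper-catalysed allylic substitution the fully substituted iodine-bearing terminus blocks the SN2' path, so direct displacement should give the skipped diene with the alkenyl iodide intact.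

**Step 15**
Reactants: 23 (E)-2-iodohexa-2,5-diene; 17 9-hydroxy-9-isopropyl-4-(prop-1-en-2-yl)tricyclo[5.2.1.0^1,5]decan-3-one
Product: 25 3-[(2E)-hexa-2,5-dien-2-yl]-9-isopropyl-4-(prop-1-en-2-yl)tricyclo[5.2.1.0^1,5]decane-3,9-diol (alkenyl group syn to the methano bridge and trans to isopropenyl), via alkenyllithium 24 (not isolated)
Conditions: t-BuLi (2 equiv per iodide), Et2O, −78 °C; then 17, LaCl3·2LiCl, THF, −78 °C (3 equiv of 24)
Reagents that add atoms: none
Why: Iodine–lithium exchange with retention is followed by lanthanum-assisted 1,2-addition, which suppresses enolisation, and attack anti to the adjacent isopropenyl group should set the carbinol centre.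

**Step 16**
Reactants: 25 3-[(2E)-hexa-2,5-dien-2-yl]-9-isopropyl-4-(prop-1-en-2-yl)tricyclo[5.2.1.0^1,5]decane-3,9-diol
Product: 26 4-(1-bromobut-3-enyl)-10-hydroxy-10-isopropyl-4-methyl-5-(prop-1-en-2-yl)tricyclo[6.2.1.0^1,6]undecan-3-one
Conditions: NBS (1.05 equiv), CH2Cl2, −40 °C, dark
Reagents that add atoms: N-bromosuccinimide O=C1CCC(=O)N1Br
Why: NBS transfers Br+ reversibly to the trisubstituted alkene, and in the bromonium ion the ring bond from the carbinol carbon to the isopropenyl-bearing CH stands antiperiplanar to the breaking C–Br bond, so that CH migrates to the methyl-bearing carbon while the carbinol becomes the ketone; this is a halonium-induced semipinacol rearrangement, the closest known type being the NBS-promoted ring expansion of 1-alkenylcycloalkanols. No ring is closed by a new bond between remote atoms: the five-membered ring grows to the six-membered ring B by a suprafacial 1,2-shift with retention at the migrating CH and inversion at the terminus. The quaternary centre is controlled by the reactive rotamer, in which the small OH lies next to the vinylic methyl group and the ring CH2 next to the vinylic H (least A1,2 and A1,3 strain), so the migrating carbon should reach one alkene face only and place CH3 trans to the fusion H. The CHBr centre follows from anti addition to the E alkene, which puts Br cis to CH3 and equatorial once ring A is closed. Selectivities needed are site (trisubstituted over 1,1-disubstituted and monosubstituted alkene, with unproductive bromonium ions reverting), migrating group (secondary allylic CH over the CH2 next to the bridgehead) and rearrangement over epoxide or bromohydrin formation (aprotic medium, no base).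

**Step 17**
Reactants: 26 4-(1-bromobut-3-enyl)-10-hydroxy-10-isopropyl-4-methyl-5-(prop-1-en-2-yl)tricyclo[6.2.1.0^1,6]undecan-3-one
Product: 27 tetracyclic bromo ketone (ring A closed as a trisubstituted cyclohexene; trans A/B fusion; Br equatorial)
Conditions: second-generation Hoveyda–Grubbs catalyst (5 mol %), PhMe, 80 °C
Reagents that add atoms: none
Why: Ring-closing metathesis joins the vicinal equatorial butenyl and isopropenyl arms into the six-membered ring A, and ketone, tertiary alcohol and secondary bromide are tolerated.

**Step 18**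
Reactants: 27 tetracyclic bromo ketone
Product: 28 tosylhydrazone of 27
Conditions: TsNHNH2, PPTS (10 mol %), EtOH, 60 °C
Reagents that add atoms: 4-methylbenzenesulfonohydrazide Cc1ccc(cc1)S(=O)(=O)NN
Why: Hydrazone condensation works on 2,2-disubstituted cyclohexanones, and the equatorial bromide cannot be displaced by the hydrazone nitrogen because that nitrogen cannot reach the rear of the C–Br bond.

**Step 19**
Reactants: 28 tosylhydrazone of 27
Product: 30 tetracyclic bromo alkene (ring B fully saturated), via tosylhydrazine 29 (not isolated)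
Conditions: catecholborane, CHCl3, −10 °C; then NaOAc·3H2O, reflux
Reagents that add atoms: none
Why: In this tosylhydrazone reduction hydroboration of the C=N bond, loss of sulfinate and loss of N2 from the diazene should replace the carbonyl by CH2 under conditions mild enough for the secondary bromide and the trisubstituted alkene.

**Step 20**
Reactants: 30 tetracyclic bromo alkene
Product: 32 target CNP0362628.1, via organomercurial 31 (not isolated)
Conditions: Hg(OAc)2, THF/H2O, 23 °C; then NaBH4, aq NaOH, 0 °C
Reagents that add atoms: water O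
Why: In this oxymercuration–demercuration divalent mercury should bind the alkene face away from the axial angular methyl group, and water should open the mercurinium ion trans-diaxially at the methyl-bearing carbon, so Markovnikov and stereoelectronic preferences both lead to the axial tertiary alcohol with equatorial CH3.

**Compound list**

| No. | Name | SMILES | Role |
|---|---|---|---|
| 1 | methyl 4-oxobutanoate | COC(=O)CCC=O | starting material |
| 2 | 2-allyl-4,4,5,5-tetramethyl-1,3,2-dioxaborolane | C=CCB1OC(C)(C)C(C)(C)O1 | starting material |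
| 3 | methyl (4R)-4-hydroxyhept-6-enoate | C=CC[C@H](O)CCC(=O)OC | intermediate |
| 4 | methyl (4R)-4-[(tert-butyldimethylsilyl)oxy]hept-6-enoate | C=CC[C@H](O[Si](C)(C)C(C)(C)C)CCC(=O)OC | intermediate |
| 5 | (4R)-4-[(tert-butyldimethylsilyl)oxy]hept-6-enal | C=CC[C@H](O[Si](C)(C)C(C)(C)C)CCC=O | intermediate |
| 6 | 4-methylpent-1-en-3-one | C=CC(=O)C(C)C | starting material |
| 7 | (9R)-9-[(tert-butyldimethylsilyl)oxy]-2-methyldodec-11-ene-3,6-dione | C=CC[C@H](O[Si](C)(C)C(C)(C)C)CCC(=O)CCC(=O)C(C)C | intermediate |
| 8 | 2-[2-(tert-butyldimethylsilyloxy)pent-4-enyl]-3-isopropylcyclopent-2-en-1-one | C=CC[C@H](O[Si](C)(C)C(C)(C)C)CC1=C(C(C)C)CCC1=O | intermediate |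
| 9 | 2-[2-(tert-butyldimethylsilyloxy)pent-4-enyl]-3-isopropylcyclopent-2-en-1-ol | C=CC[C@H](O[Si](C)(C)C(C)(C)C)CC1=C(C(C)C)CCC1O | intermediate |
| 10 | 1-[2-(tert-butyldimethylsilyloxy)pent-4-enyl]-2-isopropylcyclopenta-1,3-diene | C=CC[C@H](O[Si](C)(C)C(C)(C)C)CC1=C(C(C)C)C=CC1 | intermediate |
| 11 | 3-(tert-butyldimethylsilyloxy)-9-isopropyltricyclo[5.2.1.0^1,5]dec-8-ene | CC(C)C1=C[C@@H]2C[C@H]3C[C@H](O[Si](C)(C)C(C)(C)C)C[C@@]31C2 | intermediate |
| 12 | exo-8-(acetoxymercurio) derivative of 13 | CC(C)[C@]1(O)[C@@H]([Hg]OC(C)=O)[C@@H]2C[C@H]3C[C@H](O[Si](C)(C)C(C)(C)C)C[C@@]31C2 | intermediate |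
| 13 | 3-(tert-butyldimethylsilyloxy)-9-isopropyltricyclo[5.2.1.0^1,5]decan-9-ol; OH exo | CC(C)[C@]1(O)C[C@@H]2C[C@H]3C[C@H](O[Si](C)(C)C(C)(C)C)C[C@@]31C2 | intermediate |
| 14 | 9-isopropyltricyclo[5.2.1.0^1,5]decane-3,9-diol | CC(C)[C@]1(O)C[C@@H]2C[C@H]3C[C@H](O)C[C@@]31C2 | intermediate |
| 15 | 9-hydroxy-9-isopropyltricyclo[5.2.1.0^1,5]decan-3-one | CC(C)[C@]1(O)C[C@@H]2C[C@H]3CC(=O)C[C@@]31C2 | intermediate |
| 16 | 2-bromopropene | CC(Br)=C | starting material |
| 17 | 9-hydroxy-9-isopropyl-4-(prop-1-en-2-yl)tricyclo[5.2.1.0^1,5]decan-3-one | CC(C)[C@]1(O)C[C@@H]2C[C@H]3[C@H](C(C)=C)C(=O)C[C@@]31C2 | intermediate |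
| 18 | but-2-yn-1-ol | CC#CCO | starting material |
| 19 | (E)-alkenylzirconocene chloride zirconium alkoxide | C/C([Zr](Cl)(C1C=CC=C1)C1C=CC=C1)=C\CO[Zr](Cl)(C1C=CC=C1)C1C=CC=C1 | intermediate |
| 20 | (E)-3-iodobut-2-en-1-ol | C/C(I)=C\CO | intermediate |
| 21 | (E)-1-bromo-3-iodobut-2-ene | C/C(I)=C\CBr | intermediate |
| 22 | vinylmagnesium bromide | C=C[Mg]Br | starting material |
| 23 | (E)-2-iodohexa-2,5-diene | I/C(C)=C/CC=C | intermediate |
| 24 | (Z)-hexa-2,5-dien-2-yllithium | [Li]/C(C)=C/CC=C | intermediate |
| 25 | 3-[(2E)-hexa-2,5-dien-2-yl]-9-isopropyl-4-(prop-1-en-2-yl)tricyclo[5.2.1.0^1,5]decane-3,9-diol | CC(C)[C@]1(O)C[C@@H]2C[C@H]3[C@H](C(C)=C)[C@@](O)(/C(C)=C/CC=C)C[C@@]31C2 | intermediate |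
| 26 | 4-(1-bromobut-3-enyl)-10-hydroxy-10-isopropyl-4-methyl-5-(prop-1-en-2-yl)tricyclo[6.2.1.0^1,6]undecan-3-one | CC(C)[C@]1(O)C[C@@H]2C[C@H]3[C@H](C(C)=C)[C@](C)(C(=O)C[C@@]31C2)[C@@H](Br)CC=C | intermediate |
| 27 | tetracyclic bromo ketone; ring A cyclohexene | CC(C)[C@]1(O)C[C@@H]2C[C@H]3[C@H]4[C@](C)(C(=O)C[C@@]31C2)[C@@H](Br)CC=C4C | intermediate |
| 28 | tosylhydrazone of 27 | CC(C)[C@]1(O)C[C@@H]2C[C@H]3[C@H]4[C@](C)(C(=NNS(=O)(=O)c5ccc(C)cc5)C[C@@]31C2)[C@@H](Br)CC=C4C | intermediate |
| 29 | tosylhydrazine from 28 | CC(C)[C@]1(O)C[C@@H]2C[C@H]3[C@H]4[C@](C)(C(NNS(=O)(=O)c5ccc(C)cc5)C[C@@]31C2)[C@@H](Br)CC=C4C | intermediate |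
| 30 | tetracyclic bromo alkene; ring B saturated | CC(C)[C@]1(O)C[C@@H]2C[C@H]3[C@H]4[C@](C)(CC[C@@]31C2)[C@@H](Br)CC=C4C | intermediate |
| 31 | axial acetoxymercurio derivative of 32 | CC(C)[C@]1(O)C[C@@H]2C[C@H]3[C@H]4[C@](C)(CC[C@@]31C2)[C@@H](Br)C[C@H]([Hg]OC(C)=O)[C@@]4(C)O | intermediate |
| 32 | CNP0362628.1 | CC(C)[C@]1(O)C[C@@H]2C[C@H]3[C@H]4[C@](C)(CC[C@@]31C2)[C@@H](Br)CC[C@@]4(C)O | target |

**Step count**
Total steps: 20. Longest linear sequence: 17 (steps 1 to 11 and 15 to 20).

**Steps most likely to fail**

**Step 16.** The bromonium ion may open through the other rotamer, which would cost facial selectivity at the new quaternary carbon. Br+ may also be consumed at the isopropenyl group, or the ion may collapse to the epoxide.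

**Step 7.** The remote silyloxy centre may give poor facial selectivity, and the diene may be lost by dimerisation.

The fallback moves stereocontrol from the substrate to a catalyst. It sets out from 9 and comes back at 11.
- Cross metathesis of 9 with crotonaldehyde (second-generation Hoveyda–Grubbs catalyst) gives the enal F1.
- Acid dehydration gives the cyclopentadienyl enal F2.
- Iminium catalysis with the suitable enantiomer of 5-benzyl-2,2,3-trimethylimidazolidin-4-one hydrochloride at 0 °C effects an enantioface-selective intramolecular Diels–Alder reaction. It gives the endo aldehyde F3.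
- Decarbonylation with RhCl(PPh3)3 in hot PhCN gives 11.

**Step 11.** Enolisation may go toward the CH2 next to the bridgehead, assisted by the nearby lithium alkoxide. The new double bond may also migrate into conjugation.

**Further compounds**
F1 | step 7 | (E)-5-(tert-butyldimethylsilyloxy)-6-(5-hydroxy-2-isopropylcyclopent-1-enyl)hex-2-enal | O=C/C=C/C[C@H](O[Si](C)(C)C(C)(C)C)CC1=C(C(C)C)CCC1O
F2 | step 7 | (E)-5-(tert-butyldimethylsilyloxy)-6-(2-isopropylcyclopenta-1,3-dienyl)hex-2-enal | O=C/C=C/C[C@H](O[Si](C)(C)C(C)(C)C)CC1=C(C(C)C)C=CC1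
F3 | step 7 | 3-(tert-butyldimethylsilyloxy)-9-isopropyltricyclo[5.2.1.0^1,5]dec-8-ene-6-endo-carbaldehyde | CC(C)C1=C[C@@H]2[C@H](C=O)[C@H]3C[C@H](O[Si](C)(C)C(C)(C)C)C[C@@]31C2
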